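**Retrosynthetic overview**

1. Numbering: ring B (seven-membered) is C1(=C11H2)–C2(OH)–C3H2–C4–C5(OH)–C6–C10; ring A (cyclopentene) is C6–C7(CH3)=C8–C9–C10; C4 carries the side chain C13(CH3)–C15(OAc)–C16(OAc)–C17=C18. The strategy rests on C3: it is the only CH2 of ring B and lies between C2 (reachable at the ketone level) and the branch carbon C4, so ring B is opened at C2–C3 to a C2 acyl radical and a C4=C3H2 methylene that already bears the side chain.
2. After ring closure: C11–O elimination to the exocyclic methylene, C2 reduction, C17 ether → aldehyde → Wittig (C17=C18), acetonide → diacetate, desilylation.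
3. Radical precursor: a trans-2,3-disubstituted cyclopentanone from cyclopent-2-en-1-one by enantioselective Mukaiyama–Michael addition (C10–C1) and boron aldol of the resulting enol ether with an α-methylene aldehyde (C6–C5); C7 ketone → enol triflate → methyl alkene; ester → Se-phenyl selenoester.
4. α-Methylene aldehyde: (S)-glyceraldehyde acetonide and a (Z)-crotylborane (C13, C15), acetonide shift to C15/C16, hydroboration–oxidation, α-methylenation (C3).
5. Ring order: ring A is bought as cyclopentenone; ring B is the only ring formed, in step 16.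

Key step: step 16

Remark on the chemistry: C1 is a transient stereocentre that becomes sp2 again in step 18; it is drawn 1S throughout, and any 1R epimer formed in step 9 is expected to follow the same steps and converge at the enone.

Abbreviations: PMB = 4-methoxybenzyl, TBS = tert-butyldimethylsilyl, TIPS = triisopropylsilyl, Ipc = isopinocampheyl, Chx = cyclohexyl. Locants C1–C18 are those of the overview.

**Route**

Step 1
Reactants: 1 (S)-2,2-dimethyl-1,3-dioxolane-4-carbaldehyde [(S)-glyceraldehyde acetonide]; 2 (Z)-but-2-ene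
Product: 5 (1S,2R)-1-[(4S)-2,2-dimethyl-1,3-dioxolan-4-yl]-2-methylbut-3-en-1-ol, via (Z)-crotylpotassium 3 (not isolated), via (Z)-crotyldiisopinocampheylborane 4 (not isolated)
Conditions: 2, KOt-Bu, n-BuLi, THF, −78 → −45 °C; (−)-Ipc2BOMe [from (+)-α-pinene], −78 °C; BF3·OEt2; 1, −78 °C; NaOH, H2O2, 0 °C → rt
Reagents that add atoms: none
Why: Brown crotylboration, in which the (Z)-crotylborane reacts through a chair transition state to give the 13,15-syn adduct and the Ipc groups from (+)-α-pinene direct attack to the Si face of the aldehyde, so that 15S and the 15,16-syn (threo) relation are set by reagent control against the Felkin preference of the α-alkoxy aldehyde.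

Step 2
Reactants: 5 (1S,2R)-1-[(4S)-2,2-dimethyl-1,3-dioxolan-4-yl]-2-methylbut-3-en-1-ol
Product: 6 [(4S,5S)-5-[(2R)-but-3-en-2-yl]-2,2-dimethyl-1,3-dioxolan-4-yl]methanol
Conditions: TsOH·H2O (cat.), acetone, rt
Reagents that add atoms: none
Why: Acid-catalysed acetal equilibration should move the isopropylidene group to the threo C15/C16 diol, because the trans-4,5-disubstituted dioxolane is thermodynamically preferred to the terminal one; the primary C17 hydroxyl is freed and no stereocentre is touched.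

Step 3
Reactants: 6 [(4S,5S)-5-[(2R)-but-3-en-2-yl]-2,2-dimethyl-1,3-dioxolan-4-yl]methanol
Product: 7 (4S,5S)-4-[(2R)-but-3-en-2-yl]-5-[(4-methoxybenzyloxy)methyl]-2,2-dimethyl-1,3-dioxolane
Conditions: NaH, PMBCl, Bu4NI (cat.), THF/DMF, 0 °C → rt
Reagents that add atoms: 4-methoxybenzyl chloride COc1ccc(CCl)cc1
Why: Williamson etherification of the primary alkoxide masks C17 as an ether that survives all steps up to the late oxidative unmasking.

Step 4
Reactants: 7 (4S,5S)-4-[(2R)-but-3-en-2-yl]-5-[(4-methoxybenzyloxy)methyl]-2,2-dimethyl-1,3-dioxolane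
Product: 9 (3R)-3-[(4S,5S)-5-[(4-methoxybenzyloxy)methyl]-2,2-dimethyl-1,3-dioxolan-4-yl]butan-1-ol, via B-alkyl-9-BBN adduct 8 (not isolated)
Conditions: 9-BBN, THF, 0 °C → rt; NaOH, H2O2, 0 °C
Reagents that add atoms: hydrogen peroxide OO
Why: Hydroboration–oxidation with the bulky borane places boron, and then oxygen, on the terminal vinyl carbon (C5) with anti-Markovnikov selectivity.

Step 5
Reactants: 9 (3R)-3-[(4S,5S)-5-[(4-methoxybenzyloxy)methyl]-2,2-dimethyl-1,3-dioxolan-4-yl]butan-1-ol
Product: 10 (3R)-3-[(4S,5S)-5-[(4-methoxybenzyloxy)methyl]-2,2-dimethyl-1,3-dioxolan-4-yl]butanal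
Conditions: Dess–Martin periodinane, NaHCO3, CH2Cl2, 0 °C → rt
Reagents that add atoms: none
Why: Dess–Martin oxidation of the primary alcohol under buffered, non-epimerising conditions gives the C5 aldehyde without touching the acetal or the PMB ether.

Step 6
Reactants: 10 (3R)-3-[(4S,5S)-5-[(4-methoxybenzyloxy)methyl]-2,2-dimethyl-1,3-dioxolan-4-yl]butanal
Product: 12 (3R)-3-[(4S,5S)-5-[(4-methoxybenzyloxy)methyl]-2,2-dimethyl-1,3-dioxolan-4-yl]-2-methylidenebutanal, via Mannich base 11 (not isolated)
Conditions: Me2N=CH2+ I− (Eschenmoser's salt), Et3N, CH2Cl2, rt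
Reagents that add atoms: N,N-dimethylmethyleneiminium iodide C=[N+](C)C.[I-]
Why: Mannich reaction at C4 followed by β-elimination of dimethylamine (α-methylenation of an aldehyde) brings in C3 as the methylene of a 2-substituted acrolein; the C13 centre is not α to the carbonyl and is not at risk.

Step 7
Reactants: 13 methyl 3-hydroxypropanoate
Product: 14 methyl 3-[(tert-butyldimethylsilyl)oxy]propanoate
Conditions: TBSCl, imidazole, CH2Cl2, 0 °C → rt
Reagents that add atoms: tert-butyldimethylsilyl chloride CC(C)(C)[Si](C)(C)Cl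
Why: Standard silylation protects the future C11 oxygen as an ether that is a poor leaving group, so that the ester enolate and later acyl derivatives do not eliminate.

Step 8
Reactants: 14 methyl 3-[(tert-butyldimethylsilyl)oxy]propanoate
Product: 16 1-methoxy-1-(trimethylsilyloxy)-3-[(tert-butyldimethylsilyl)oxy]prop-1-ene (silyl ketene acetal, mainly the isomer shown), via lithium ester enolate 15 (not isolated)
Conditions: LDA, TMSCl (in situ), THF, −78 °C → rt; non-aqueous work-up
Reagents that add atoms: chlorotrimethylsilane C[Si](C)(C)Cl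
Why: Kinetic ester enolisation with immediate O-silylation gives the silyl ketene acetal, and trapping at −78 °C outruns β-elimination of silanolate.

Step 9
Reactants: 16 1-methoxy-1-(trimethylsilyloxy)-3-[(tert-butyldimethylsilyl)oxy]prop-1-ene; 17 cyclopent-2-en-1-one
Product: 18 methyl (2S)-3-[(tert-butyldimethylsilyl)oxy]-2-[(1R)-3-(trimethylsilyloxy)cyclopent-2-en-1-yl]propanoate
Conditions: (R)-3,3-diphenyl-1-(o-tolyl)tetrahydro-1H,3H-pyrrolo[1,2-c][1,3,2]oxazaborole·HN(SO2CF3)2 (20 mol%), Ph3PO (25 mol%), toluene, −20 °C; Et3N quench, filtration, used crude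
Reagents that add atoms: none
Why: Chiral Lewis acid-catalysed Mukaiyama–Michael addition in which the boron-bound enone is attacked at C10 on the face left open by the catalyst aryl group and the silyl group passes (through Ph3PO) to the enolate oxygen, which keeps the C6=C7 enol ether regiodefined; the catalyst antipode from (R)-diphenylprolinol is assigned from the α-C–H···O binding model as the one giving 10R, and the other antipode would be taken if the sense proved opposite.

Step 10
Reactants: 18 methyl (2S)-3-[(tert-butyldimethylsilyl)oxy]-2-[(1R)-3-(trimethylsilyloxy)cyclopent-2-en-1-yl]propanoate; 12 (3R)-3-[(4S,5S)-5-[(4-methoxybenzyloxy)methyl]-2,2-dimethyl-1,3-dioxolan-4-yl]-2-methylidenebutanal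
Product: 20 aldol adduct (methyl ester at C2, C11–OTBS, C7 ketone, C5–OH, C4=C3H2, C15/C16 acetonide, C17–OPMB; 1S,5S,6R,10R,13R,15S,16S), via dicyclohexylboron enolate 19 (not isolated)
Conditions: Chx2BOTf, CH2Cl2, 0 °C, then Me3SiOTf removed in vacuo; 12, CH2Cl2, −78 °C; pH 7 buffer, MeOH, H2O2, 0 °C
Reagents that add atoms: none
Why: Silicon-to-boron exchange of the silyl enol ether with the dialkylboron triflate gives the cyclic (E)-boron enolate regiospecifically without a base that would attack the ester, and its aldol reaction through a chair Zimmerman–Traxler transition state on the face anti to the C10 substituent should give the 6,10-trans, 5,6-anti adduct.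

Step 11
Reactants: 20 aldol adduct
Product: 21 C5 TBS ether of 20 (1S,5S,6R,10R,13R,15S,16S)
Conditions: TBSOTf, 2,6-lutidine, CH2Cl2, −78 → 0 °C
Reagents that add atoms: tert-butyldimethylsilyl triflate CC(C)(C)[Si](C)(C)OS(=O)(=O)C(F)(F)F
Why: Silylation of the hindered β-hydroxy ketone with the silyl triflate blocks retro-aldol cleavage and lactonisation onto the C2 ester and installs the group that later directs hydrogen transfer at C4.

Step 12
Reactants: 21 C5 TBS ether
Product: 23 C7=C8 enol triflate (1S,5S,6R,10R,13R,15S,16S), via potassium enolate 22 (not isolated)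
Conditions: KHMDS, THF, −78 °C; PhNTf2, −78 → 0 °C
Reagents that add atoms: N-phenylbis(trifluoromethanesulfonimide) O=S(=O)(N(c1ccccc1)S(=O)(=O)C(F)(F)F)C(F)(F)F
Why: Kinetic deprotonation of the ketone at the unhindered C8 methylene (not at C6, whose enolate would expel the C5 silyloxy group, and not at the less acidic ester) and O-triflation fix the alkene at C7=C8.

Step 13
Reactants: 23 C7=C8 enol triflate
Product: 24 C7-methyl cyclopentene methyl ester (1S,5S,6S,10R,13R,15S,16S)
Conditions: Pd(PPh3)4 (zerovalent palladium, 5 mol%), Me2Zn, THF, 0 °C → rt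
Reagents that add atoms: dimethylzinc C[Zn]C
Why: Negishi coupling of the alkenyl triflate with the methylzinc reagent gives the trisubstituted C7(CH3)=C8 alkene and tolerates the ester, the silyl ethers and the allylic C5 ether.

Step 14
Reactants: 24 C7-methyl cyclopentene methyl ester
Product: 25 C2 carboxylic acid (1S,5S,6S,10R,13R,15S,16S)
Conditions: LiOH·H2O, THF/MeOH/H2O, 40 °C; then aq. HCl to pH 4, 0 °C
Reagents that add atoms: lithium hydroxide [Li+].[OH-]
Why: Saponification of the methyl ester; hydroxide does not form the ester enolate, so the β-silyloxy group is not eliminated, and epimerisation at C1 is without consequence.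

Step 15
Reactants: 25 C2 carboxylic acid
Product: 26 Se-phenyl selenoester, the radical precursor (C2(=O)SePh, C1–CH2OTBS, C5–OTBS, C4=C3H2, C15/C16 acetonide, C17–OPMB; 1S,5S,6S,10R,13R,15S,16S)
Conditions: N-(phenylseleno)phthalimide, PBu3, CH2Cl2, −20 °C → rt
Reagents that add atoms: N-(phenylselanyl)phthalimide O=C1N([Se]c2ccccc2)C(=O)c2ccccc12
Why: Activation of the acid as an acyloxyphosphonium salt and attack by phenylselenolate give the acyl selenide under neutral conditions; C11 is kept as a silyl ether here because an ester leaving group β to the acidic C1–H of an acyl selenide would invite elimination.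

Step 16
Reactants: 26 Se-phenyl selenoester
Product: 27 trans-fused hydroazulen-2-one (C2 ketone, C1–CH2OTBS, C5–OTBS, new C4–H; 1S,4S,5R,6S,10R,13R,15S,16S)
Conditions: Bu3SnH (1.3 equiv), AIBN (0.2 equiv), benzene (0.005 M), 80 °C, syringe-pump addition over 6 h
Reagents that add atoms: none
Why: The tin radical abstracts the phenylseleno group and the nucleophilic C2 acyl radical adds to the unsubstituted terminus C3 of the 1,1-disubstituted alkene, forming C2–C3, after which the tertiary C4 radical takes hydrogen from Bu3SnH and carries the chain; the closest known reaction type is the 7-endo cyclisation of acyl radicals from phenyl selenoesters onto 1,1-disubstituted alkenes. Ring B closes in the 7-endo-trig mode because the 6-exo carbon C4 is fully substituted, and the trans C6/C10 substituents give the trans-fused hydroazulene. The new C4 stereocentre is set by hydrogen transfer to the ring face anti to the adjacent C5 silyl ether, which places the side chain cis to C5–O as in the target. The step needs 7-endo over 6-exo closure, ring closure ahead of decarbonylation of the α-branched acyl radical and ahead of direct reduction, and no attack on the other alkenes. These are secured by the substitution at C4, by high dilution with slow stannane addition, by the strain of the norbornanone that transannular 5-exo attack on C8 would create from chains held pseudo-diequatorial, and by masking the prenyl alkene as the C17 ether so that the C4 radical has no 5-exo trap. The C2 ketone is the oxidation level needed for the allylic alcohol and the C11 silyloxymethyl group is the latent exocyclic methylene.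

Step 17
Reactants: 27 trans-fused hydroazulen-2-one
Product: 28 C11 alcohol (β-hydroxy ketone; 1S,4S,5R,6S,10R,13R,15S,16S)
Conditions: HF·pyridine, pyridine, THF, 0 °C
Reagents that add atoms: none
Why: Buffered fluoride cleaves the primary C11 silyl ether much faster than the secondary C5 silyl ether flanked by two branched carbons, and leaves the acetonide and the PMB ether intact.

Step 18
Reactants: 28 C11 alcohol
Product: 30 α-methylene ketone (C1=C11H2, C2=O; 4S,5R,6S,10R,13R,15S,16S), via C11 mesylate 29 (not isolated)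
Conditions: MsCl, Et3N (excess), CH2Cl2, 0 °C → rt
Reagents that add atoms: none
Why: Mesylation of the primary alcohol and E1cB elimination of the β-mesyloxy ketone give the exocyclic enone and remove the C1 stereocentre; the mild amine base and short reaction time limit isomerisation to the endocyclic enone.

Step 19
Reactants: 30 α-methylene ketone
Product: 31 (2R)-allylic alcohol (2R,4S,5R,6S,10R,13R,15S,16S)
Conditions: (S)-2-methyl-CBS-oxazaborolidine (0.5 equiv), catecholborane, toluene, −78 °C
Reagents that add atoms: none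
Why: Corey–Bakshi–Shibata reduction gives 1,2-reduction of the enone under reagent control, the alkenyl carbon C1 acting as the large and the C3 methylene as the small group, so that the S catalyst should deliver 2R whatever the facial bias of the seven-membered ring.

Step 20
Reactants: 31 (2R)-allylic alcohol
Product: 32 C2 TIPS ether (2R,4S,5R,6S,10R,13R,15S,16S)
Conditions: TIPSOTf, 2,6-lutidine, CH2Cl2, 0 °C
Reagents that add atoms: triisopropylsilyl triflate CC(C)[Si](C(C)C)(C(C)C)OS(=O)(=O)C(F)(F)F
Why: Silylation protects the allylic alcohol against the coming oxidations with a group robust enough to survive the later acidic acetonide cleavage.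

Step 21
Reactants: 32 C2 TIPS ether
Product: 33 C17 primary alcohol (2R,4S,5R,6S,10R,13R,15S,16S)
Conditions: DDQ, CH2Cl2/pH 7 buffer, 0 °C
Reagents that add atoms: none
Why: Oxidative cleavage of the PMB ether by DDQ unmasks C17 without affecting the silyl ethers, the acetonide or the alkenes.

Step 22
Reactants: 33 C17 primary alcohol
Product: 34 C17 aldehyde (2R,4S,5R,6S,10R,13R,15S,16R; the C16 descriptor changes by priority only)
Conditions: Dess–Martin periodinane, NaHCO3, CH2Cl2, 0 °C → rt
Reagents that add atoms: none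
Why: Buffered Dess–Martin oxidation gives the α-alkoxy aldehyde without epimerisation; the trans-dioxolane is in any case the thermodynamically preferred arrangement at C16.

Step 23
Reactants: 34 C17 aldehyde
Product: 35 C17=C18 alkene (2-methylprop-1-enyl group on the dioxolane; 2R,4S,5R,6S,10R,13R,15S,16S)
Conditions: i-PrPPh3+ I−, n-BuLi, THF, 0 °C; 34, −78 → 0 °C
Reagents that add atoms: isopropyltriphenylphosphonium iodide CC(C)[P+](c1ccccc1)(c1ccccc1)c1ccccc1.[I-]
Why: Wittig reaction of the non-stabilised isopropylidene ylide with the aldehyde installs the prenyl-type alkene, which is only now safe because no radical step follows.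

Step 24
Reactants: 35 C17=C18 alkene
Product: 36 C15,C16-diol (2R,4S,5R,6S,10R,13R,15S,16S)
Conditions: PPTS, MeOH, 40 °C
Reagents that add atoms: none
Why: Acid-catalysed transacetalisation to methanol cleaves the acetonide at the ketal carbon (not at the allylic C16–O bond), while the hindered C5 TBS and the C2 TIPS ethers are expected to hold under these mild conditions.

Step 25
Reactants: 36 C15,C16-diol
Product: 37 C15,C16-diacetate (2R,4S,5R,6S,10R,13R,15S,16S)
Conditions: Ac2O, pyridine, DMAP (cat.), CH2Cl2, rt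
Reagents that add atoms: acetic anhydride CC(=O)OC(C)=O
Why: DMAP-catalysed acylation esterifies the only two free hydroxyls, C2 and C5 being silylated.

Step 26
Reactants: 37 C15,C16-diacetate
Product: 38 CNP0423623.2 (target; 2R,4S,5R,6S,10R,13R,15S,16S)
Conditions: HF·pyridine, pyridine, THF, 0 → 40 °C
Reagents that add atoms: none
Why: Fluoride-mediated desilylation under weakly acidic, non-nucleophilic conditions removes both silyl ethers without cleaving or migrating the acetates.

**Compound list**

1 | (S)-2,2-dimethyl-1,3-dioxolane-4-carbaldehyde | O=C[C@@H]1COC(C)(C)O1 | starting material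
2 | (Z)-but-2-ene | C/C=C\C | starting material
3 | (Z)-crotylpotassium | C/C=C\[CH2-].[K+] | intermediate (not isolated)
4 | (Z)-crotyldiisopinocampheylborane, Ipc groups from (+)-α-pinene | C/C=C\CB([C@@H]1C[C@@H]2C[C@H]([C@H]1C)C2(C)C)[C@@H]1C[C@@H]2C[C@H]([C@H]1C)C2(C)C | intermediate (not isolated)
5 | (1S,2R)-1-[(4S)-2,2-dimethyl-1,3-dioxolan-4-yl]-2-methylbut-3-en-1-ol | C=C[C@@H](C)[C@H](O)[C@@H]1COC(C)(C)O1 | intermediate
6 | [(4S,5S)-5-[(2R)-but-3-en-2-yl]-2,2-dimethyl-1,3-dioxolan-4-yl]methanol | C=C[C@@H](C)[C@@H]1OC(C)(C)O[C@H]1CO | intermediate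
7 | (4S,5S)-4-[(2R)-but-3-en-2-yl]-5-[(4-methoxybenzyloxy)methyl]-2,2-dimethyl-1,3-dioxolane | C=C[C@@H](C)[C@@H]1OC(C)(C)O[C@H]1COCc1ccc(OC)cc1 | intermediate
8 | B-alkyl-9-BBN adduct of 7 (boron on C5) | B1(CC[C@@H](C)[C@@H]3OC(C)(C)O[C@H]3COCc4ccc(OC)cc4)C2CCCC1CCC2 | intermediate (not isolated)
9 | (3R)-3-[(4S,5S)-5-[(4-methoxybenzyloxy)methyl]-2,2-dimethyl-1,3-dioxolan-4-yl]butan-1-ol | OCC[C@@H](C)[C@@H]1OC(C)(C)O[C@H]1COCc1ccc(OC)cc1 | intermediate
10 | (3R)-3-[(4S,5S)-5-[(4-methoxybenzyloxy)methyl]-2,2-dimethyl-1,3-dioxolan-4-yl]butanal | O=CC[C@@H](C)[C@@H]1OC(C)(C)O[C@H]1COCc1ccc(OC)cc1 | intermediate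
11 | Mannich base, 2-[(dimethylamino)methyl] derivative of 10 (C4 epimers) | CN(C)CC(C=O)[C@@H](C)[C@@H]1OC(C)(C)O[C@H]1COCc1ccc(OC)cc1 | intermediate (not isolated)
12 | (3R)-3-[(4S,5S)-5-[(4-methoxybenzyloxy)methyl]-2,2-dimethyl-1,3-dioxolan-4-yl]-2-methylidenebutanal | C=C(C=O)[C@@H](C)[C@@H]1OC(C)(C)O[C@H]1COCc1ccc(OC)cc1 | intermediate
13 | methyl 3-hydroxypropanoate | COC(=O)CCO | starting material
14 | methyl 3-[(tert-butyldimethylsilyl)oxy]propanoate | COC(=O)CCO[Si](C)(C)C(C)(C)C | intermediate
15 | lithium enolate of 14 | CO\C([O-])=C/CO[Si](C)(C)C(C)(C)C.[Li+] | intermediate (not isolated)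
16 | 1-methoxy-1-(trimethylsilyloxy)-3-[(tert-butyldimethylsilyl)oxy]prop-1-ene | CO\C(O[Si](C)(C)C)=C/CO[Si](C)(C)C(C)(C)C | intermediate
17 | cyclopent-2-en-1-one | O=C1C=CCC1 | starting material
18 | methyl (2S)-3-[(tert-butyldimethylsilyl)oxy]-2-[(1R)-3-(trimethylsilyloxy)cyclopent-2-en-1-yl]propanoate | COC(=O)[C@H](CO[Si](C)(C)C(C)(C)C)[C@@H]1CCC(O[Si](C)(C)C)=C1 | intermediate
19 | dicyclohexylboron enolate corresponding to 18 | COC(=O)[C@H](CO[Si](C)(C)C(C)(C)C)[C@@H]1CCC(OB(C2CCCCC2)C2CCCCC2)=C1 | intermediate (not isolated)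
20 | aldol adduct: methyl 2-[(1R,2R)-2-{(1S,3R)-1-hydroxy-2-methylidene-3-[(4S,5S)-5-(PMB-oxymethyl)-2,2-dimethyl-1,3-dioxolan-4-yl]butyl}-3-oxocyclopentyl]-3-(TBS-oxy)propanoate, (2S) | COC(=O)[C@H](CO[Si](C)(C)C(C)(C)C)[C@@H]1CCC(=O)[C@H]1[C@H](O)C(=C)[C@@H](C)[C@@H]2OC(C)(C)O[C@H]2COCc3ccc(OC)cc3 | intermediate
21 | C5 TBS ether of 20 | COC(=O)[C@H](CO[Si](C)(C)C(C)(C)C)[C@@H]1CCC(=O)[C@H]1[C@H](O[Si](C)(C)C(C)(C)C)C(=C)[C@@H](C)[C@@H]2OC(C)(C)O[C@H]2COCc3ccc(OC)cc3 | intermediate
22 | potassium C7(O)=C8 enolate of 21 | COC(=O)[C@H](CO[Si](C)(C)C(C)(C)C)[C@@H]1CC=C([O-])[C@H]1[C@H](O[Si](C)(C)C(C)(C)C)C(=C)[C@@H](C)[C@@H]2OC(C)(C)O[C@H]2COCc3ccc(OC)cc3.[K+] | intermediate (not isolated)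
23 | C7=C8 enol triflate | COC(=O)[C@H](CO[Si](C)(C)C(C)(C)C)[C@@H]1CC=C(OS(=O)(=O)C(F)(F)F)[C@H]1[C@H](O[Si](C)(C)C(C)(C)C)C(=C)[C@@H](C)[C@@H]2OC(C)(C)O[C@H]2COCc3ccc(OC)cc3 | intermediate
24 | C7-methyl cyclopentene methyl ester | COC(=O)[C@H](CO[Si](C)(C)C(C)(C)C)[C@@H]1CC=C(C)[C@H]1[C@H](O[Si](C)(C)C(C)(C)C)C(=C)[C@@H](C)[C@@H]2OC(C)(C)O[C@H]2COCc3ccc(OC)cc3 | intermediate
25 | C2 carboxylic acid | OC(=O)[C@H](CO[Si](C)(C)C(C)(C)C)[C@@H]1CC=C(C)[C@H]1[C@H](O[Si](C)(C)C(C)(C)C)C(=C)[C@@H](C)[C@@H]2OC(C)(C)O[C@H]2COCc3ccc(OC)cc3 | intermediate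
26 | Se-phenyl selenoester (radical precursor) | O=C([Se]c5ccccc5)[C@H](CO[Si](C)(C)C(C)(C)C)[C@@H]1CC=C(C)[C@H]1[C@H](O[Si](C)(C)C(C)(C)C)C(=C)[C@@H](C)[C@@H]3OC(C)(C)O[C@H]3COCc4ccc(OC)cc4 | intermediate
27 | trans-fused hydroazulen-2-one with C1–CH2OTBS, C5–OTBS and the C4 side chain | O=C1C[C@@H]([C@@H](C)[C@@H]3OC(C)(C)O[C@H]3COCc4ccc(OC)cc4)[C@@H](O[Si](C)(C)C(C)(C)C)[C@@H]2C(C)=CC[C@H]2[C@H]1CO[Si](C)(C)C(C)(C)C | intermediate
28 | C11 alcohol (β-hydroxy ketone) | O=C1C[C@@H]([C@@H](C)[C@@H]3OC(C)(C)O[C@H]3COCc4ccc(OC)cc4)[C@@H](O[Si](C)(C)C(C)(C)C)[C@@H]2C(C)=CC[C@H]2[C@H]1CO | intermediate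
29 | C11 mesylate | O=C1C[C@@H]([C@@H](C)[C@@H]3OC(C)(C)O[C@H]3COCc4ccc(OC)cc4)[C@@H](O[Si](C)(C)C(C)(C)C)[C@@H]2C(C)=CC[C@H]2[C@H]1COS(C)(=O)=O | intermediate (not isolated)
30 | α-methylene ketone (C1=C11H2, C2=O) | C=C1C(=O)C[C@@H]([C@@H](C)[C@@H]3OC(C)(C)O[C@H]3COCc4ccc(OC)cc4)[C@@H](O[Si](C)(C)C(C)(C)C)[C@@H]2C(C)=CC[C@@H]12 | intermediate
31 | (2R)-allylic alcohol | C=C1[C@H](O)C[C@@H]([C@@H](C)[C@@H]3OC(C)(C)O[C@H]3COCc4ccc(OC)cc4)[C@@H](O[Si](C)(C)C(C)(C)C)[C@@H]2C(C)=CC[C@@H]12 | intermediate
32 | C2 TIPS ether | C=C1[C@H](O[Si](C(C)C)(C(C)C)C(C)C)C[C@@H]([C@@H](C)[C@@H]3OC(C)(C)O[C@H]3COCc4ccc(OC)cc4)[C@@H](O[Si](C)(C)C(C)(C)C)[C@@H]2C(C)=CC[C@@H]12 | intermediate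
33 | C17 primary alcohol | C=C1[C@H](O[Si](C(C)C)(C(C)C)C(C)C)C[C@@H]([C@@H](C)[C@@H]3OC(C)(C)O[C@H]3CO)[C@@H](O[Si](C)(C)C(C)(C)C)[C@@H]2C(C)=CC[C@@H]12 | intermediate
34 | C17 aldehyde | C=C1[C@H](O[Si](C(C)C)(C(C)C)C(C)C)C[C@@H]([C@@H](C)[C@@H]3OC(C)(C)O[C@H]3C=O)[C@@H](O[Si](C)(C)C(C)(C)C)[C@@H]2C(C)=CC[C@@H]12 | intermediate
35 | C17=C18 alkene with C15/C16 acetonide | C=C1[C@H](O[Si](C(C)C)(C(C)C)C(C)C)C[C@@H]([C@@H](C)[C@@H]3OC(C)(C)O[C@H]3C=C(C)C)[C@@H](O[Si](C)(C)C(C)(C)C)[C@@H]2C(C)=CC[C@@H]12 | intermediate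
36 | C15,C16-diol | C=C1[C@H](O[Si](C(C)C)(C(C)C)C(C)C)C[C@@H]([C@@H](C)[C@H](O)[C@H](C=C(C)C)O)[C@@H](O[Si](C)(C)C(C)(C)C)[C@@H]2C(C)=CC[C@@H]12 | intermediate
37 | C15,C16-diacetate, C2 TIPS and C5 TBS ethers | C=C1[C@H](O[Si](C(C)C)(C(C)C)C(C)C)C[C@@H]([C@@H](C)[C@H](OC(C)=O)[C@H](C=C(C)C)OC(C)=O)[C@@H](O[Si](C)(C)C(C)(C)C)[C@@H]2C(C)=CC[C@@H]12 | intermediate
38 | CNP0423623.2 | C=C1[C@H](O)C[C@@H]([C@@H](C)[C@H](OC(C)=O)[C@H](C=C(C)C)OC(C)=O)[C@@H](O)[C@@H]2C(C)=CC[C@@H]12 | target

**Step count and risks**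

Total steps: 26. Longest linear sequence: 23 steps (steps 1–6, then 10–26); the branch from methyl 3-hydroxypropanoate runs 20 steps.

Steps most likely to fail:

1. Step 16 (radical ring closure). The α-branched acyl radical may lose carbon monoxide before it closes, may attack C8 of the cyclopentene across the ring (5-exo, norbornanone-type), or may take hydrogen too early. Fallback by ring-closing metathesis and conjugate reduction, setting out from ester 24 and returning at ketone 27: reduction of 24 with i-Bu2AlH (CH2Cl2, −78 °C) would give the C2 aldehyde F1, and vinylmagnesium bromide (THF, −78 °C) would give the C2 vinyl carbinol F2 as a mixture of C2 epimers. Ring-closing metathesis between this vinyl group and the C4 methylene with second-generation Hoveyda–Grubbs catalyst RuCl2(H2IMes)(=CH–C6H4-2-OiPr) (toluene, 80 °C) would close ring B as the cycloheptenol F3, the vinyl CH becoming C3. Dess–Martin oxidation would give the cycloheptenone F4, and conjugate reduction with [(Ph3P)CuH]6 (benzene, rt) should deliver hydride to C4 anti to the C5 silyl ether and so give 27.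

2. Step 9 (enantioselective Mukaiyama–Michael addition). Facial discrimination or turnover may be insufficient with the substituted ketene acetal, and the enol silane may be lost on work-up. Fallback by resolution through the chiral aldehyde, setting out from 16 and 17 and returning at 20: the achiral Lewis acid Ph3CSbCl6 (5 mol%, CH2Cl2, −78 °C) would give the racemic adduct, that is 18 together with the enantiomeric enol ether F5. Step 10 on this mixture with enantiopure 12 would give 20 and the diastereomeric aldol adduct F6, which differs from 20 at every ring centre relative to the side chain and would be removed by chromatography (at this stage or after silylation).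

3. Step 10 (boron aldol). Silicon-to-boron exchange may be incomplete, and Me3SiOTf may open a competing open-transition-state pathway that erodes the C5 configuration; the C5 hydroxyl may also lactonise onto the C2 ester. Fallback by reductive enolate generation, setting out from 18 and returning at 20: N-bromosuccinimide (THF, −78 °C) would convert the enol ether into the C6 bromo ketone F7. CrCl2 (divalent chromium) with catalytic LiI in THF, in the presence of 12, would then reduce the C–Br bond to the chromium enolate at C6 only, and its Reformatsky-type aldol reaction is known to favour the anti adduct 20.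

**Further compounds**

F1 | step 16 | C2 aldehyde from ester 24 | O=C[C@H](CO[Si](C)(C)C(C)(C)C)[C@@H]1CC=C(C)[C@H]1[C@H](O[Si](C)(C)C(C)(C)C)C(=C)[C@@H](C)[C@@H]3OC(C)(C)O[C@H]3COCc4ccc(OC)cc4
F2 | step 16 | C2 vinyl carbinol (C2 epimers) | C=CC(O)[C@H](CO[Si](C)(C)C(C)(C)C)[C@@H]1CC=C(C)[C@H]1[C@H](O[Si](C)(C)C(C)(C)C)C(=C)[C@@H](C)[C@@H]3OC(C)(C)O[C@H]3COCc4ccc(OC)cc4
F3 | step 16 | cycloheptenol with C3=C4 (C2 epimers) | OC1C=C([C@@H](C)[C@@H]3OC(C)(C)O[C@H]3COCc4ccc(OC)cc4)[C@@H](O[Si](C)(C)C(C)(C)C)[C@@H]2C(C)=CC[C@H]2[C@H]1CO[Si](C)(C)C(C)(C)C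
F4 | step 16 | cycloheptenone (C2=O, C3=C4) | O=C1C=C([C@@H](C)[C@@H]3OC(C)(C)O[C@H]3COCc4ccc(OC)cc4)[C@@H](O[Si](C)(C)C(C)(C)C)[C@@H]2C(C)=CC[C@H]2[C@H]1CO[Si](C)(C)C(C)(C)C
F5 | step 9 | enantiomer of enol ether 18 | COC(=O)[C@@H](CO[Si](C)(C)C(C)(C)C)[C@H]1CCC(O[Si](C)(C)C)=C1
F6 | step 9 | diastereomeric aldol adduct from F5 and 12 | COC(=O)[C@@H](CO[Si](C)(C)C(C)(C)C)[C@H]1CCC(=O)[C@@H]1[C@@H](O)C(=C)[C@@H](C)[C@@H]2OC(C)(C)O[C@H]2COCc3ccc(OC)cc3
F7 | step 10 | C6 bromo ketone (C6 epimers) | COC(=O)[C@H](CO[Si](C)(C)C(C)(C)C)[C@@H]1CCC(=O)C1Br
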